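Ring B of the ent-drimane core is opened at C7–C8 and C9–C10. The cut exploits the fact that C8 (bearing the C12 methyl) and C9 (bearing C11) are neighbours and together equal methyl but-2-ynoate, while C10=C5–C6=C7 is a vinylcyclohexene carried by ring A. One intermolecular [4+2] addition forms both bonds, closes ring B and sets quaternary C10. Its precursor is the enantiopure 4-vinylcyclohex-4-ene-1,2-diol of ring A. Its trans C2/C3 diol is tied diequatorially into a disiloxane ring, so that the pseudoaxial C4 methyl screens one diene face.

Key step: step 9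

Assumptions and design remarks
- Drimane numbering (C1–C12) is also used for the monocyclic ring-A compounds. Re-reading the target SMILES gives (2S,3S,5S,9R,10R). The C10 methyl, O3 and C11 lie on one face; H5, H9 and O2 lie on the other. Both carbinol oxygens are equatorial, so this is the ent-drimane series.
- Lock: a trans-fused isopropylidene acetal is strained and is opened by aluminium Lewis acids, which the sluggish dienophile needs. The 1,1,3,3-tetraisopropyldisiloxane-1,3-diyl (TIPDS) bridge enforces the same diequatorial geometry. It tolerates EtAlCl2, LDA and TsOH and leaves with fluoride.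
- trans-Diol: hydride addition to a C2 ketone next to C3–O would be steered by the axial C4 methyl (1,3 to C2) towards the cis-diol. The carbonyl is therefore placed at C3 and the hydroxyl at C2, where axial hydride delivery gives the trans-diequatorial diol.
- C7=C8: amide bases remove a C12 methyl proton from hindered 2-methylcyclohexene carboxylates, not a C7 proton. Deconjugation is therefore planned to give the C8=C12 methylene, which acid then moves into the ring.
- Absolute configuration comes from an enzymatic kinetic resolution, so half of the racemic diol is given up.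

Step 1
Reactants: 1 2-methylcyclohexane-1,3-dione
Product: 2 3-isobutoxy-2-methylcyclohex-2-en-1-one
Conditions: i-BuOH, TsOH·H2O (cat.), toluene, Dean–Stark, reflux
Reagents that add atoms: isobutanol, CC(C)CO
Why: Acid-catalysed vinylogous esterification of a symmetrical cyclic 1,3-dione with azeotropic removal of water is routine and can give only one enol ether.

Step 2
Reactants: 2 3-isobutoxy-2-methylcyclohex-2-en-1-one
Product: 4 (±)-3-isobutoxy-2,6-dimethylcyclohex-2-en-1-one, via lithium enolate 3 (not isolated)
Conditions: LDA, THF, −78 °C; MeI, −78 → 0 °C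
Reagents that add atoms: iodomethane, CI
Why: Stork–Danheiser alkylation: LDA removes the kinetic α′ proton at ring C6 and the cross-conjugated enolate is C-methylated there, placing the future C10 methyl; the new stereocentre is racemic and is erased in step 4.

Step 3
Reactants: 4 (±)-3-isobutoxy-2,6-dimethylcyclohex-2-en-1-one; 5 vinylmagnesium bromide
Product: 7 (±)-2,4-dimethyl-3-vinylcyclohex-2-en-1-one, via carbinol 6 (not isolated)
Conditions: THF, 0 °C → rt; then 1 M HCl, rt
Reagents that add atoms: water, O
Why: Stork–Danheiser carbonyl transposition: 1,2-addition of the Grignard reagent to the vinylogous ester and acid hydrolysis of the resulting 3-alkoxy allylic carbinol move the carbonyl to the former enol-ether carbon (future C3) and leave the vinyl group (C6=C7) on future C5.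

Step 4
Reactants: 7 (±)-2,4-dimethyl-3-vinylcyclohex-2-en-1-one
Product: 9 2,2,4-trimethyl-3-vinylcyclohex-3-en-1-one, via potassium dienolate 8 (not isolated)
Conditions: KOt-Bu, t-BuOH–THF, 0 °C; MeI (1.1 equiv, slow addition)
Reagents that add atoms: iodomethane, CI
Why: Deconjugative α-methylation of an enone: under equilibrating conditions tert-butoxide removes the γ proton (future C10–H), the extended dienolate is methylated at its α carbon (future C4) as in the classical gem-dimethylation of enones, and the double bond ends up as C5=C10, which completes the achiral diene ketone.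

Step 5
Reactants: 9 2,2,4-trimethyl-3-vinylcyclohex-3-en-1-one
Product: 11 (±)-6-hydroxy-2,2,4-trimethyl-3-vinylcyclohex-3-en-1-one, via potassium enolate 10 (not isolated)
Conditions: KHMDS, THF, −78 °C; 2-(phenylsulfonyl)-3-phenyloxaziridine, −78 °C; AcOH
Reagents that add atoms: 2-(phenylsulfonyl)-3-phenyloxaziridine, O=S(=O)(N1OC1c1ccccc1)c1ccccc1
Why: Davis hydroxylation of a ketone enolate: C4 is quaternary, so the C3 ketone can enolise only towards C2, and the N-sulfonyloxaziridine transfers oxygen to the enolate at −78 °C without touching the diene, giving the racemic acyloin.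

Step 6
Reactants: 11 (±)-6-hydroxy-2,2,4-trimethyl-3-vinylcyclohex-3-en-1-one
Product: 12 (±)-trans-4-ethenyl-3,3,5-trimethylcyclohex-4-ene-1,2-diol
Conditions: NaBH4, MeOH, −20 → 0 °C
Reagents that add atoms: none
Why: Substrate-controlled borohydride reduction: hydride adds axially to C3 from the face opposite the pseudoaxial C4 methyl, as in 2-hydroxy-3-oxo-4,4-dimethyl terpenoids, so O3 becomes equatorial and trans to the equatorial O2.

Step 7
Reactants: 12 (±)-trans-4-ethenyl-3,3,5-trimethylcyclohex-4-ene-1,2-diol
Product: 13 (1S,2S)-4-ethenyl-3,3,5-trimethylcyclohex-4-ene-1,2-diol (drimane 2S,3S)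
Conditions: Amano lipase PS (immobilised), vinyl acetate, MTBE, 30 °C, stopped just past half conversion; chromatography
Reagents that add atoms: none
Why: Lipase-catalysed kinetic resolution of a trans-cycloalkane-1,2-diol: by the empirical size rule for lipases the (R)-carbinol at the unhindered C2 position of the (R,R)-enantiomer should be acetylated, the (S,S)-diol is left behind, and its enantiomeric purity rises as conversion passes one half.

Step 8
Reactants: 13 (1S,2S)-4-ethenyl-3,3,5-trimethylcyclohex-4-ene-1,2-diol
Product: 14 TIPDS-locked diene: the 1,2-O-(1,1,3,3-tetraisopropyldisiloxane-1,3-diyl) derivative of 13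
Conditions: TIPDSCl2, imidazole, DMF, rt → 40 °C
Reagents that add atoms: 1,3-dichloro-1,1,3,3-tetraisopropyldisiloxane, CC(C)[Si](Cl)(C(C)C)O[Si](Cl)(C(C)C)C(C)C
Why: Cyclic disiloxane protection of a vicinal diol: the less hindered O2 is silylated first and the second Si–Cl closes onto O3 intramolecularly, which is possible only for gauche (diequatorial) oxygens and therefore freezes the ring-A half-chair without touching either stereocentre.

Step 9
Reactants: 14 TIPDS-locked diene; 15 methyl but-2-ynoate
Product: 16 methyl (2S,3S,10R)-2,3-O-(tetraisopropyldisiloxane-1,3-diyl)-2,3-dihydroxy-ent-drima-5,8-dien-11-oate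
Conditions: 15 (3 equiv), EtAlCl2 (2 equiv), CH2Cl2, −40 °C → rt; then 1 M HCl
Reagents that add atoms: none
Why: EtAlCl2 binds the ester carbonyl of 15 and lowers its LUMO, so a normal-electron-demand, concerted but strongly asynchronous [4+2] cycloaddition becomes possible at or below room temperature, where the [1,5]-hydrogen shift open to this Z-methyl diene at high temperature is frozen out. The closest known reactions are the thermal and Lewis-acid-promoted additions of acetylenic esters to 1-vinyl-2,6,6-trimethylcyclohexene-type dienes. Ring B (six-membered) closes by intermolecular suprafacial addition across C7 and C10 and emerges as a 1,4-cyclohexadiene with C5=C6 and C8=C9. Regiochemistry follows from the unhindered, most nucleophilic terminus C7 attacking the β carbon of the activated ynoate (future C8), which leaves the ester-bearing carbon (C9) to bond to C10. The only new stereocentre, C10, is set by the face of attack: the disiloxane ring holds O2 and O3 diequatorial, this fixes the half-chair with one C4 methyl pseudoaxial on the O3 face, and the dienophile enters from the other face and pushes the C10 methyl onto the O3 face (10R). An alkyne raises no endo/exo question, so facial and regiochemical control are all the step needs.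

Step 10
Reactants: 16 Diels–Alder adduct
Product: 17 methyl (2S,3S,5S,10R)-2,3-O-(tetraisopropyldisiloxane-1,3-diyl)-2,3-dihydroxy-ent-drim-8-en-11-oate
Conditions: H2 (4 atm), 10% Pd/C, EtOAc, rt
Reagents that add atoms: none
Why: Heterogeneous syn-hydrogenation, known for acetylenic-ester adducts of this diene type: only the trisubstituted C5=C6 bond is reduced, the tetrasubstituted conjugated C8=C9 bond being inert, and hydrogen arrives on the face opposite the axial C10 and C4 methyls, which sets H5 trans to the C10 methyl (5S).

Step 11
Reactants: 17 conjugated ester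
Product: 19 methyl (2S,3S,5S,9R,10R)-2,3-O-(tetraisopropyldisiloxane-1,3-diyl)-2,3-dihydroxy-ent-drim-8(12)-en-11-oate, via lithium dienolate 18 (not isolated)
Conditions: LDA, THF–DMPU, −78 → −20 °C; cannulated into AcOH–THF, −78 °C
Reagents that add atoms: none
Why: Kinetic deconjugation of an α,β-unsaturated ester (γ-deprotonation, α-protonation): in 2-methylcyclohexene-1-carboxylates flanked by a quaternary carbon the amide takes a C12 methyl proton, and the cross-conjugated dienolate is protonated at C9 on the face away from the axial C10 methyl, which sets H9 (9R, equatorial ester) and leaves a C8=C12 methylene.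

Step 12
Reactants: 19 exocyclic-methylene ester
Product: 20 methyl (2S,3S,5S,9R,10R)-2,3-O-(tetraisopropyldisiloxane-1,3-diyl)-2,3-dihydroxy-ent-drim-7-en-11-oate
Conditions: TsOH·H2O (20 mol%), toluene, 70 °C
Reagents that add atoms: none
Why: Brønsted-acid exo-to-endo alkene isomerisation, the γ-to-α change known from cyclogeranates and ionones: reversible protonation of the methylene gives the tertiary C8 cation, which loses a C7 proton to the more substituted C7=C8 alkene, while loss of the electron-poor C9–H next to the ester is slow, so C9 is untouched and reconjugation is avoided.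

Step 13
Reactants: 20 β,γ-unsaturated ester
Product: 21 (2S,3S,5S,9R,10R)-2,3-O-(tetraisopropyldisiloxane-1,3-diyl)-ent-drim-7-ene-2,3,11-triol (free C11–OH)
Conditions: LiAlH4, Et2O, 0 °C; aqueous NaOH work-up
Reagents that add atoms: none
Why: Standard LiAlH4 reduction of a β,γ-unsaturated ester to the primary alcohol (the drimenate-to-drimenol type of reduction) is faster than enolisation, so C9 and the C7=C8 bond are kept and the disiloxane survives at 0 °C.

Step 14
Reactants: 21 C11 alcohol; 22 umbelliferone (7-hydroxycoumarin)
Product: 23 7-O-[(2S,3S,5S,9R,10R)-2,3-O-(tetraisopropyldisiloxane-1,3-diyl)-2,3-dihydroxy-ent-drim-7-en-11-yl]umbelliferone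
Conditions: PPh3, DIAD, THF–toluene, 0 → 40 °C
Reagents that add atoms: none
Why: Mitsunobu etherification: the acidic phenol (pKa about 8) displaces the oxyphosphonium of the primary C11 alcohol, no stereocentre is involved, and the two secondary oxygens are masked.

Step 15
Reactants: 23 protected ether
Product: 24 target CNP0124364.1, 7-{[(2S,3S,5S,9R,10R)-2,3-dihydroxy-ent-drim-7-en-11-yl]oxy}coumarin
Conditions: TBAF, AcOH, THF, 0 °C → rt
Reagents that add atoms: none
Why: Fluoride cleavage of the disiloxane under acetic acid buffering frees both carbinols without strong acid, so the C7=C8 bond does not migrate, and without free alkoxide or hydroxide, so the coumarin lactone stays closed.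

Compound list
1 | 2-methylcyclohexane-1,3-dione | CC1C(=O)CCCC1=O | starting material
2 | 3-isobutoxy-2-methylcyclohex-2-en-1-one | CC1=C(OCC(C)C)CCCC1=O | intermediate
3 | lithium cross-conjugated enolate of 2 (not isolated) | CC1=C(OCC(C)C)CCC=C1[O-].[Li+] | intermediate
4 | (±)-3-isobutoxy-2,6-dimethylcyclohex-2-en-1-one | CC1CCC(OCC(C)C)=C(C)C1=O | intermediate
5 | vinylmagnesium bromide | C=C[Mg]Br | starting material
6 | 3-isobutoxy-2,6-dimethyl-1-vinylcyclohex-2-en-1-ol, diastereomer mixture (not isolated) | C=CC1(O)C(C)CCC(OCC(C)C)=C1C | intermediate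
7 | (±)-2,4-dimethyl-3-vinylcyclohex-2-en-1-one | C=CC1=C(C)C(=O)CCC1C | intermediate
8 | potassium extended dienolate of 7 (not isolated) | C=CC1=C(C)CCC([O-])=C1C.[K+] | intermediate
9 | 2,2,4-trimethyl-3-vinylcyclohex-3-en-1-one (achiral) | CC1=C(C=C)C(C)(C)C(=O)CC1 | intermediate
10 | potassium enolate of 9 (not isolated) | CC1=C(C=C)C(C)(C)C([O-])=CC1.[K+] | intermediate
11 | (±)-6-hydroxy-2,2,4-trimethyl-3-vinylcyclohex-3-en-1-one | CC1=C(C=C)C(C)(C)C(=O)C(O)C1 | intermediate
12 | (±)-trans-4-ethenyl-3,3,5-trimethylcyclohex-4-ene-1,2-diol (racemate, both enantiomers written) | CC1=C(C=C)C(C)(C)[C@H](O)[C@@H](O)C1.CC1=C(C=C)C(C)(C)[C@@H](O)[C@H](O)C1 | intermediate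
13 | (1S,2S)-4-ethenyl-3,3,5-trimethylcyclohex-4-ene-1,2-diol | CC1=C(C=C)C(C)(C)[C@H](O)[C@@H](O)C1 | intermediate
14 | TIPDS-locked ring-A diene (trans-fused O–Si–O–Si–O bridge on C2/C3) | CC1=C(C=C)C(C)(C)[C@@H]2O[Si](C(C)C)(C(C)C)O[Si](C(C)C)(C(C)C)O[C@H]2C1 | intermediate
15 | methyl but-2-ynoate | CC#CC(=O)OC | starting material
16 | methyl (2S,3S,10R)-2,3-O-TIPDS-2,3-dihydroxy-ent-drima-5,8-dien-11-oate | CC1=C(C(=O)OC)[C@]2(C)C[C@@H]3O[Si](C(C)C)(C(C)C)O[Si](C(C)C)(C(C)C)O[C@H]3C(C)(C)C2=CC1 | intermediate
17 | methyl (2S,3S,5S,10R)-2,3-O-TIPDS-2,3-dihydroxy-ent-drim-8-en-11-oate | CC1=C(C(=O)OC)[C@]2(C)C[C@@H]3O[Si](C(C)C)(C(C)C)O[Si](C(C)C)(C(C)C)O[C@H]3C(C)(C)[C@H]2CC1 | intermediate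
18 | lithium cross-conjugated dienolate of 17 (C8=C12, C9=C11; not isolated) | C=C1CC[C@@H]2C(C)(C)[C@@H]3O[Si](C(C)C)(C(C)C)O[Si](C(C)C)(C(C)C)O[C@H]3C[C@@]2(C)C1=C([O-])OC.[Li+] | intermediate
19 | methyl (2S,3S,5S,9R,10R)-2,3-O-TIPDS-2,3-dihydroxy-ent-drim-8(12)-en-11-oate | C=C1CC[C@@H]2C(C)(C)[C@@H]3O[Si](C(C)C)(C(C)C)O[Si](C(C)C)(C(C)C)O[C@H]3C[C@@]2(C)[C@@H]1C(=O)OC | intermediate
20 | methyl (2S,3S,5S,9R,10R)-2,3-O-TIPDS-2,3-dihydroxy-ent-drim-7-en-11-oate | CC1=CC[C@@H]2C(C)(C)[C@@H]3O[Si](C(C)C)(C(C)C)O[Si](C(C)C)(C(C)C)O[C@H]3C[C@@]2(C)[C@@H]1C(=O)OC | intermediate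
21 | (2S,3S,5S,9R,10R)-2,3-O-TIPDS-ent-drim-7-ene-2,3,11-triol | CC1=CC[C@@H]2C(C)(C)[C@@H]3O[Si](C(C)C)(C(C)C)O[Si](C(C)C)(C(C)C)O[C@H]3C[C@@]2(C)[C@@H]1CO | intermediate
22 | umbelliferone | O=c1ccc2ccc(O)cc2o1 | starting material
23 | TIPDS-protected drimenyl umbelliferyl ether | CC1=CC[C@@H]2C(C)(C)[C@@H]3O[Si](C(C)C)(C(C)C)O[Si](C(C)C)(C(C)C)O[C@H]3C[C@@]2(C)[C@@H]1COc1ccc2ccc(=O)oc2c1 | intermediate
24 | CNP0124364.1 | CC1=CC[C@@H]2C(C)(C)[C@H](O)[C@@H](O)C[C@@]2(C)[C@@H]1COc1ccc2ccc(=O)oc2c1 | target

Total step count: 15. Longest linear sequence: 15 steps (1 → 24); 5, 15 and 22 enter as purchased reagents.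

Steps most likely to fail

1. Step 9 (key step). The cycloaddition may be too slow. Lewis-acid-induced isomerisation, ene-type addition or oligomerisation of the diene would then take over, or facial discrimination would erode on warming. The fallback sets out from 14 and changes the dienophile. Methyl 3-bromopropiolate F1 is made from methyl propiolate with NBS and catalytic AgNO3 in acetone. It is far more reactive and has the same polarisation. In toluene at 60–80 °C without Lewis acid it should add to give methyl (2S,3S,10R)-8-bromo-2,3-O-TIPDS-2,3-dihydroxy-12-nor-ent-drima-5,8-dien-11-oate F2. Negishi methylation of this β-bromo enoate (MeZnCl, catalytic Pd(dppf)Cl2, THF, 50 °C) installs C12 and returns to 16.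

2. Step 12. The migration of the double bond may stall at an exo/endo mixture, or it may drift on into conjugation (C8=C9). The fallback sets out from 17 and avoids both the amide base and the acid. Wohl–Ziegler bromination (NBS, catalytic AIBN, PhCF3, solid K2CO3, 80 °C) attacks the secondary allylic C7 position. It gives methyl (2S,3S,5S,10R)-7-bromo-2,3-O-TIPDS-2,3-dihydroxy-ent-drim-8-en-11-oate F3 as a mixture of C7 epimers. Zinc dust in AcOH–Et2O at 0 °C converts this bromide into the endocyclic zinc dienolate (C7=C8–C9=C11). That dienolate is protonated at C9 on the face away from the C10 methyl and returns to 20.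

3. Step 14. Displacement at the β-branched C11 next to quaternary C10 may be slow. The activated alcohol would then eliminate towards C9=C11 or be consumed by the hydrazide. The fallback sets out from 21 and forms the other C–O bond of the ether. Pd-catalysed aryl C–O coupling of the primary alcohol with commercial 7-bromocoumarin (tBuBrettPhos-type or RockPhos-type Pd precatalyst, Cs2CO3, toluene, 90 °C) gives 23 directly. No substitution at C11 is needed, and no compound outside the list is made (F0).

Further compounds
F1 | step 9 | methyl 3-bromopropiolate | BrC#CC(=O)OC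
F2 | step 9 | methyl (2S,3S,10R)-8-bromo-2,3-O-TIPDS-2,3-dihydroxy-12-nor-ent-drima-5,8-dien-11-oate | BrC1=C(C(=O)OC)[C@]2(C)C[C@@H]3O[Si](C(C)C)(C(C)C)O[Si](C(C)C)(C(C)C)O[C@H]3C(C)(C)C2=CC1
F3 | step 12 | methyl (2S,3S,5S,10R)-7-bromo-2,3-O-TIPDS-2,3-dihydroxy-ent-drim-8-en-11-oate (C7 epimers) | CC1=C(C(=O)OC)[C@]2(C)C[C@@H]3O[Si](C(C)C)(C(C)C)O[Si](C(C)C)(C(C)C)O[C@H]3C(C)(C)[C@H]2CC1Br
F0 | step 14 | none | none
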